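# Proposed total synthesis of CNP0297042.3

## Analysis of the target

The target is a C30 chain of two cyclohexane rings joined tail to tail. In ring A, C1 is quaternary (CH3 and a 4-methylpent-3-enoyl group), C2 is a secondary allylic carbinol and C3 carries the exocyclic alkene C3=C7. C7–C8–C8′–C7′ leads to ring B (C1′–C6′), which has the same constitution, so the centre is a 1,5-diene. The halves are not related by symmetry: C2 and C2′ are both R, but C1 is R and C1′ is S, so the hydroxyl is cis to the C1 methyl in ring A and cis to the acyl group in ring B. The molecule is therefore a union of two C1-epimeric halves and would be meso if C2 and C2′ were trigonal; this feature (C1/C1′ antipodal, C2/C2′ identical) is what the route is built on. Both trisubstituted alkenes are Z: C8 lies on the side of C2, not of C4, which is the opposite of what an aldol condensation at C3 of a C2 ketone gives. Sensitive groups are the β-hydroxy ketones with a quaternary α-carbon (retro-aldol under base), the β,γ-unsaturated ketones (conjugation) and the C2 hydroxyls, which close onto C8 whenever C8 carries a leaving group. The difficulty is that any symmetric plan (one enantiopure half, homodimerisation, two-directional ring formation under one catalyst) gives a diastereomer, and that the ketone at C2 must be reduced under reagent control while the side-chain ketones are absent.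

## Retrosynthetic reasoning

**30 ⇒ 25 + 26 (both C(=O)–CH2 bonds).** The two side-chain ketones are removed first, together. They are the most fragile groups and cannot coexist with a carbanion coupling or with a carbonyl reduction at C2. Cutting both at once makes the end-game two-directional: dialdehyde 25 takes up two prenyl units, one from each of two molecules of 26 (through 27), then 28 is oxidised to 29 and desilylated. The forward step must attack both neopentyl aldehydes with the α-carbon of the prenyl metal.

**25 ⇒ 19 + 21 (C8–C8′).** The central sp3–sp3 bond is cut because it separates the molecule into its two C1-epimeric halves. It must be made as a hetero-coupling, since the halves differ: ring A arrives as allylic bromide 19, ring B as allylic sulfone 21. The sulfone fixes the nucleophile at C8′ (no allylic transposition) and is removed from 23 by hydride under palladium catalysis; the same hydride reduces both esters to give 24. The forward steps must keep both Z alkenes.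

**19 and 21 ⇒ 11 and 12 (C8–O and the alkene geometry).** The Z geometry is not made by olefination. Each half is traced to a butenolide in which C8 is the lactone carbonyl and C2–O the ring oxygen, so C8 is held cis to C2 across C3=C7. Reduction of 11 and 12 to the diols 14 and 16, silylation to 17 and 18 and substitution at C8 to 19 and 20 carry the geometry over.

**11 and 12 ⇒ 7 and 8 ⇒ 4 (the key disconnection; C2–H bond and the lactone ring).** Both butenolides are traced to one racemic keto diester 4. C1 is never set by asymmetric synthesis: the racemate is the exact 1:1 supply of both C1 configurations that the target needs. One catalyst-controlled hydrogenation of the C2 ketone gives the 2R carbinol in both antipodes, that is, 5 and 6, which lactonise to 7 and 8. All four stereocentres of 30 are thus defined in one operation on a compound made in one step.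

**4 ⇒ 1 + 2 (C3–C7).** C1 of ketone 1 is quaternary, so its only enolate (3) is at C3; alkylation with 2 brings in C7 and C8 at the lactone oxidation level.

## Alternatives that were turned down

**Alternative 1:** (the textbook cut) C8–C8′ into two identical halves, with tail-to-tail homocoupling of one enantiopure allylic bromide A1 whose quaternary centre is set by asymmetric alkylation and whose carbinol is relayed from it. Turned down: it assumes a C2 axis that the target lacks; coupling A1 with itself gives A2, the (1R,2R,1′R,2′R) diastereomer. To reach 30 this way, A1 and its C1 epimer would both be needed, with opposite absolute configuration at C1 and opposite relative configuration at C2, so substrate control that works in one series fails in the other. That means two enantioselective sequences and two different carbinol-forming steps.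

**Alternative 2:** (biomimetic) cut C1–C2 and C1′–C2′: double intramolecular aldol of the acyclic C30 diketo dialdehyde A3, closing both rings and setting four stereocentres at once. Turned down: A3 is symmetric, so one catalyst or one metal enolate geometry gives the same relative and absolute sense in both rings (the skeleton of A2) or no selectivity at all. The target needs syn in one ring and anti in the other with the same sense at C2. In addition the ketone enolises preferentially at the CH2 between carbonyl and alkene (conjugation), the Z-enals isomerise, and A3 itself needs two Z-trisubstituted enals.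

**Alternative 3:** cut C2–C3 and C7–C8 in each ring: nickel-catalysed alkylative cyclisation of ynal A4 (aldehyde, terminal alkyne, organozinc), which would close the ring, make the carbinol and set the Z alkene by syn addition. Turned down: C2 is formed under control of C1, so each ring needs enantiopure A4 of opposite configuration and opposite diastereoselectivity, and no catalyst-controlled alkylative version is established that would let the racemate be used. The C8–C8′ unit would also have to come from an alkylzinc bearing β-hydrogens and the other ring, where hydride transfer competes.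

Key step: step 2

Assumption: 1 is used as the purchased racemate, and the facial sense of step 2 with (R)-BINAP is taken from the β-keto ester chelate model (ester-bearing arm second in priority, giving R); it would be confirmed on 14 and 16 by MTPA ester analysis before material is carried on.

Remark on locants: in the bicyclic lactones (7–13, 15) the benzofuranone positions C7, C7a, C3a, C3, C2 are the target atoms C1, C2, C3, C7, C8.

## Steps

Step 1
Reactants: 1 methyl 1-methyl-2-oxocyclohexane-1-carboxylate (racemic); 2 methyl bromoacetate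
Product: 4 methyl 3-(2-methoxy-2-oxoethyl)-1-methyl-2-oxocyclohexane-1-carboxylate (racemic; both C3 epimers), via lithium enolate 3 (not isolated)
Conditions: LiN(iPr)2 (1.05 equiv), THF, −78 °C; then 2, −78 → −20 °C
Reagents that add atoms: none
Why: Ketone enolate alkylation (SN2); C1 is quaternary, so deprotonation can only occur at C3 and 3 is formed regiospecifically; the new C3 centre is left uncontrolled because step 3 makes it trigonal.

Step 2
Reactants: 4 methyl 3-(2-methoxy-2-oxoethyl)-1-methyl-2-oxocyclohexane-1-carboxylate
Product: 7 methyl (7R,7aR)-7-methyl-2-oxooctahydro-1-benzofuran-7-carboxylate and 8 its (7S,7aR) diastereomer (each as C3a epimers; carried on as the mixture), via 1R hydroxy diester 5 (not isolated), via 1S hydroxy diester 6 (not isolated)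
Conditions: H2 (100 atm), RuCl2[(R)-BINAP] (2 mol%), MeOH, 80 °C; then 4-MeC6H4SO3H·H2O (cat.), toluene, 80 °C
Reagents that add atoms: none
Why: Noyori hydrogenation of a β-keto ester: the ketone oxygen and the carbonyl of the C1 ester chelate ruthenium, and the Ru–H adds to the C2 carbonyl inside this six-membered chelate, the face being chosen by the BINAP quadrants and not by the substrate. The closest known cases are the hydrogenations of racemic α,α-disubstituted β-keto esters and of 2-oxocycloalkanecarboxylates, in which both antipodes are reduced with the same catalyst-dictated carbinol configuration. The new stereocentre C2 (C7a) should therefore be R in both antipodes of 4 while C1 is untouched, so the racemate becomes 5 (1R,2R) and 6 (1S,2R), the two halves of the target, and one operation defines all four stereocentres of 30. The ring that closes is the γ-lactone, by 5-exo-trig acyl substitution of the C2 hydroxyl on the side-chain ester under acid; it holds C8 cis to C2–O (the later Z geometry) and masks the hydroxyl. C3 (C3a) is epimerisable and left uncontrolled because step 3 removes it. The selectivity needed is reagent control over the small substrate bias (CH3 against CO2CH3 at C1) for both antipodes, and chelation by the β-ester (six-membered) rather than by the side-chain γ-ester (seven-membered), which would deliver hydride to the other face; the near-equal size of the two C1 substituents and the chelate ring size secure these. Esters are inert and no alkene is present yet, which is why the reduction is placed here.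

Step 3
Reactants: 7 and 8 (the mixture from step 2)
Product: 11 methyl (7R,7aR)-7-methyl-2-oxo-2,4,5,6,7,7a-hexahydro-1-benzofuran-7-carboxylate and 12 its (7S,7aR) diastereomer (separated by chromatography), via selenide 9 (not isolated), via selenide 10 (not isolated)
Conditions: LiN(iPr)2, THF, −78 °C; PhSeBr; then H2O2, pyridine, CH2Cl2, 0 °C → rt
Reagents that add atoms: none
Why: α-Selenenylation of the lactone and selenoxide syn-elimination; the only hydrogen β to selenium is C3a–H, so the alkene can only form as C3=C3a (target C7=C3) and both C3a epimers converge; the five-membered ring fixes C8 cis to C2–O, and the two remaining diastereomers differ only in the cis or trans relation at C7/C7a and should separate on silica.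

Step 4
Reactants: 11 methyl (7R,7aR)-7-methyl-2-oxo-2,4,5,6,7,7a-hexahydro-1-benzofuran-7-carboxylate
Product: 14 methyl (1R,2R,3Z)-2-hydroxy-3-(2-hydroxyethylidene)-1-methylcyclohexane-1-carboxylate, via lactol 13 (not isolated)
Conditions: iBu2AlH (1.1 equiv), CH2Cl2, −78 °C; MeOH; then NaBH4, CeCl3·7H2O, MeOH, −20 °C
Reagents that add atoms: none
Why: 1,2-Reduction of the butenolide carbonyl stops at lactol 13 at −78 °C, the neopentyl methyl ester being slower, and the quench with methanol keeps the medium non-acidic so that 13 is not dehydrated to the furan; Luche reduction of the ring-opened Z hydroxy enal then gives the diol without touching the ester or the alkene, whose Z geometry is inherited from the ring.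

Step 5
Reactants: 12 methyl (7S,7aR)-7-methyl-2-oxo-2,4,5,6,7,7a-hexahydro-1-benzofuran-7-carboxylate
Product: 16 methyl (1S,2R,3Z)-2-hydroxy-3-(2-hydroxyethylidene)-1-methylcyclohexane-1-carboxylate, via lactol 15 (not isolated)
Conditions: iBu2AlH (1.1 equiv), CH2Cl2, −78 °C; MeOH; then NaBH4, CeCl3·7H2O, MeOH, −20 °C
Reagents that add atoms: none
Why: Same lactone-to-lactol reduction and Luche reduction as in step 4, on the C1 epimer.

Step 6
Reactants: 14 methyl (1R,2R,3Z)-2-hydroxy-3-(2-hydroxyethylidene)-1-methylcyclohexane-1-carboxylate
Product: 17 methyl (1R,2R,3Z)-2-[(tert-butyldimethylsilyl)oxy]-3-{2-[(tert-butyldimethylsilyl)oxy]ethylidene}-1-methylcyclohexane-1-carboxylate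
Conditions: TBSOTf (3 equiv), 2,6-lutidine, CH2Cl2, −78 → 0 °C
Reagents that add atoms: tert-butyldimethylsilyl triflate, CC(C)(C)[Si](C)(C)OS(=O)(=O)C(F)(F)F
Why: Silylation of both hydroxyls with a silyl triflate, strong enough for the neopentyl C2 hydroxyl; the C2 silyl ether blocks closure onto C8 and later blocks retro-aldol.

Step 7
Reactants: 16 methyl (1S,2R,3Z)-2-hydroxy-3-(2-hydroxyethylidene)-1-methylcyclohexane-1-carboxylate
Product: 18 methyl (1S,2R,3Z)-2-[(tert-butyldimethylsilyl)oxy]-3-{2-[(tert-butyldimethylsilyl)oxy]ethylidene}-1-methylcyclohexane-1-carboxylate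
Conditions: TBSOTf (3 equiv), 2,6-lutidine, CH2Cl2, −78 → 0 °C
Reagents that add atoms: tert-butyldimethylsilyl triflate, CC(C)(C)[Si](C)(C)OS(=O)(=O)C(F)(F)F
Why: Same double silylation as step 6.

Step 8
Reactants: 17 methyl (1R,2R,3Z)-2-[(tert-butyldimethylsilyl)oxy]-3-{2-[(tert-butyldimethylsilyl)oxy]ethylidene}-1-methylcyclohexane-1-carboxylate
Product: 19 methyl (1R,2R,3Z)-3-(2-bromoethylidene)-2-[(tert-butyldimethylsilyl)oxy]-1-methylcyclohexane-1-carboxylate
Conditions: Ph3PBr2 (1.2 equiv), CH2Cl2, 0 °C
Reagents that add atoms: triphenylphosphine dibromide, BrP(Br)(c1ccccc1)(c1ccccc1)c1ccccc1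
Why: Direct conversion of a silyl ether into a bromide: the primary allylic silyl ether gives the alkoxyphosphonium ion and bromide displaces by SN2 at C8, while the hindered neopentyl C2 silyl ether should not react; SN2 at the primary carbon keeps the Z alkene.

Step 9
Reactants: 18 methyl (1S,2R,3Z)-2-[(tert-butyldimethylsilyl)oxy]-3-{2-[(tert-butyldimethylsilyl)oxy]ethylidene}-1-methylcyclohexane-1-carboxylate
Product: 20 methyl (1S,2R,3Z)-3-(2-bromoethylidene)-2-[(tert-butyldimethylsilyl)oxy]-1-methylcyclohexane-1-carboxylate
Conditions: Ph3PBr2 (1.2 equiv), CH2Cl2, 0 °C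
Reagents that add atoms: triphenylphosphine dibromide, BrP(Br)(c1ccccc1)(c1ccccc1)c1ccccc1
Why: Same bromodesilylation as step 8.

Step 10
Reactants: 20 methyl (1S,2R,3Z)-3-(2-bromoethylidene)-2-[(tert-butyldimethylsilyl)oxy]-1-methylcyclohexane-1-carboxylate
Product: 21 methyl (1S,2R,3Z)-2-[(tert-butyldimethylsilyl)oxy]-1-methyl-3-[2-(phenylsulfonyl)ethylidene]cyclohexane-1-carboxylate
Conditions: PhSO2Na (1.5 equiv), DMF, 0 °C → rt
Reagents that add atoms: sodium benzenesulfinate, [Na+].[O-]S(=O)c1ccccc1
Why: SN2 S-alkylation of the sulfinate by the primary allylic bromide; attack at C3 (SN2′) would build a fully substituted ring carbon and is not expected.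

Step 11
Reactants: 21 methyl (1S,2R,3Z)-2-[(tert-butyldimethylsilyl)oxy]-1-methyl-3-[2-(phenylsulfonyl)ethylidene]cyclohexane-1-carboxylate; 19 methyl (1R,2R,3Z)-3-(2-bromoethylidene)-2-[(tert-butyldimethylsilyl)oxy]-1-methylcyclohexane-1-carboxylate
Product: 23 coupled diester sulfone (ring A 1R,2R,3Z; ring B 1′S,2′R,3′Z; both C2–O silylated; PhSO2 on C8′; both C8′ epimers), via lithiated sulfone 22 (not isolated)
Conditions: LiN(iPr)2 (1.05 equiv), THF, −78 °C; then 19, −78 → −40 °C
Reagents that add atoms: none
Why: Allyl sulfone alkylation: the α-sulfonyl carbanion 22 reacts at C8′ with the primary allylic bromide by SN2, forming C8–C8′ with both Z alkenes retained; intramolecular attack of 22 on its own ester would need a bridgehead alkene and is not expected, and the C8′ epimers converge in step 12.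

Step 12
Reactants: 23 coupled diester sulfone
Product: 24 bis(hydroxymethyl) diene (CH2OH on C1 and C1′; C2–O and C2′–O silylated; CIP 1S,2R,1′R,2′R,3Z,3′Z with unchanged geometry)
Conditions: LiHBEt3 (8 equiv), PdCl2[Ph2P(CH2)3PPh2] (10 mol%), THF, 0 °C → rt
Reagents that add atoms: none
Why: Palladium-catalysed hydride desulfonylation: zerovalent palladium ionises the allylic sulfone and hydride is delivered to the less substituted terminus C8′, so C7′=C3′ stays in place; its geometry holds because syn–anti exchange at the fully substituted terminus C3′ would need a tertiary σ-allyl; the same hydride reduces both hindered methyl esters to primary alcohols.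

Step 13
Reactants: 24 bis(hydroxymethyl) diene
Product: 25 dialdehyde (CHO on C1 and C1′; 1R,2R,1′S,2′R,3Z,3′Z; C2–O and C2′–O silylated)
Conditions: Dess–Martin periodinane (3 equiv), NaHCO3, CH2Cl2, rt
Reagents that add atoms: none
Why: Dess–Martin oxidation of neopentyl primary alcohols; the aldehydes have no α-hydrogen, so C1 and C1′ cannot epimerise.

Step 14
Reactants: 25 dialdehyde (1 equiv); 26 1-chloro-3-methylbut-2-ene (prenyl chloride; 3 equiv charged, two molecules are incorporated, one at each aldehyde)
Product: 28 bis(homoallylic alcohol) (CH(OH)CH2CH=C(CH3)2 on C1 and C1′; epimers at both new carbinols), via 3-methylbut-2-enylbarium chloride 27 (not isolated)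
Conditions: BaI2 (3 equiv), lithium biphenylide (LiC12H10, 6 equiv), THF, rt; 26 (3 equiv), −78 °C; then 25 (1 equiv), −78 °C
Reagents that add atoms: 1-chloro-3-methylbut-2-ene (the second molecule of 26 that enters the product, as a second equivalent of 27), CC(C)=CCCl
Why: Two-directional allylbarium addition to both aldehydes: each formyl group takes up one molecule of 27, so the balanced reaction consumes two molecules of 26 per molecule of 25 and the reagent is used in excess to drive the second addition. Unlike the magnesium, zinc or boron prenyl reagents, 27 reacts at its α-carbon without allylic transposition, giving the linear 4-methylpent-3-enyl carbinols; the two new carbinol centres are uncontrolled and are oxidised away in step 15.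

Step 15
Reactants: 28 bis(homoallylic alcohol)
Product: 29 bis(tert-butyldimethylsilyl) ether of the target (4-methylpent-3-enoyl on C1 and C1′)
Conditions: Dess–Martin periodinane (3 equiv), NaHCO3, CH2Cl2, 0 °C → rt
Reagents that add atoms: none
Why: Dess–Martin oxidation under buffered, non-basic conditions gives the β,γ-unsaturated ketones without moving the alkene into conjugation.

Step 16
Reactants: 29 bis(tert-butyldimethylsilyl) ether of the target
Product: 30 CNP0297042.3 (ring A 1R,2R,3Z; ring B 1′S,2′R,3′Z)
Conditions: HF·pyridine, pyridine, THF, 0 °C → rt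
Reagents that add atoms: none
Why: Silyl ether cleavage by buffered HF·pyridine; no free alkoxide or strong base is formed, which avoids retro-aldol of the β-hydroxy ketones and conjugation of the β,γ-enones.

## Compound list

1 | methyl 1-methyl-2-oxocyclohexane-1-carboxylate (racemic) | COC(=O)C1(C)CCCCC1=O | starting material
2 | methyl bromoacetate | COC(=O)CBr | starting material
3 | lithium enolate of 1 (C2=C3) | COC(=O)C1(C)CCCC=C1[O-].[Li+] | intermediate (not isolated)
4 | methyl 3-(2-methoxy-2-oxoethyl)-1-methyl-2-oxocyclohexane-1-carboxylate (racemic, C3 epimers) | COC(=O)CC1CCCC(C)(C(=O)OC)C1=O | intermediate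
5 | methyl (1R,2R)-2-hydroxy-3-(2-methoxy-2-oxoethyl)-1-methylcyclohexane-1-carboxylate (C3 epimers) | COC(=O)[C@]1(C)CCCC(CC(=O)OC)[C@H]1O | intermediate (not isolated)
6 | methyl (1S,2R)-2-hydroxy-3-(2-methoxy-2-oxoethyl)-1-methylcyclohexane-1-carboxylate (C3 epimers) | COC(=O)[C@@]1(C)CCCC(CC(=O)OC)[C@H]1O | intermediate (not isolated)
7 | methyl (7R,7aR)-7-methyl-2-oxooctahydro-1-benzofuran-7-carboxylate (C3a epimers) | COC(=O)[C@]1(C)CCCC2CC(=O)O[C@@H]12 | intermediate
8 | methyl (7S,7aR)-7-methyl-2-oxooctahydro-1-benzofuran-7-carboxylate (C3a epimers) | COC(=O)[C@@]1(C)CCCC2CC(=O)O[C@@H]12 | intermediate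
9 | methyl (7R,7aR)-7-methyl-2-oxo-3-(phenylselanyl)octahydro-1-benzofuran-7-carboxylate (C3, C3a epimers) | COC(=O)[C@]1(C)CCCC2C([Se]c3ccccc3)C(=O)O[C@@H]12 | intermediate (not isolated)
10 | methyl (7S,7aR)-7-methyl-2-oxo-3-(phenylselanyl)octahydro-1-benzofuran-7-carboxylate (C3, C3a epimers) | COC(=O)[C@@]1(C)CCCC2C([Se]c3ccccc3)C(=O)O[C@@H]12 | intermediate (not isolated)
11 | methyl (7R,7aR)-7-methyl-2-oxo-2,4,5,6,7,7a-hexahydro-1-benzofuran-7-carboxylate | COC(=O)[C@]1(C)CCCC2=CC(=O)O[C@@H]12 | intermediate
12 | methyl (7S,7aR)-7-methyl-2-oxo-2,4,5,6,7,7a-hexahydro-1-benzofuran-7-carboxylate | COC(=O)[C@@]1(C)CCCC2=CC(=O)O[C@@H]12 | intermediate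
13 | methyl (7R,7aR)-2-hydroxy-7-methyl-2,4,5,6,7,7a-hexahydro-1-benzofuran-7-carboxylate (both anomers) | COC(=O)[C@]1(C)CCCC2=CC(O)O[C@@H]12 | intermediate (not isolated)
14 | methyl (1R,2R,3Z)-2-hydroxy-3-(2-hydroxyethylidene)-1-methylcyclohexane-1-carboxylate | COC(=O)[C@]1(C)CCC/C(=C/CO)[C@H]1O | intermediate
15 | methyl (7S,7aR)-2-hydroxy-7-methyl-2,4,5,6,7,7a-hexahydro-1-benzofuran-7-carboxylate (both anomers) | COC(=O)[C@@]1(C)CCCC2=CC(O)O[C@@H]12 | intermediate (not isolated)
16 | methyl (1S,2R,3Z)-2-hydroxy-3-(2-hydroxyethylidene)-1-methylcyclohexane-1-carboxylate | COC(=O)[C@@]1(C)CCC/C(=C/CO)[C@H]1O | intermediate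
17 | methyl (1R,2R,3Z)-2-[(tert-butyldimethylsilyl)oxy]-3-{2-[(tert-butyldimethylsilyl)oxy]ethylidene}-1-methylcyclohexane-1-carboxylate | COC(=O)[C@]1(C)CCC/C(=C/CO[Si](C)(C)C(C)(C)C)[C@H]1O[Si](C)(C)C(C)(C)C | intermediate
18 | methyl (1S,2R,3Z)-2-[(tert-butyldimethylsilyl)oxy]-3-{2-[(tert-butyldimethylsilyl)oxy]ethylidene}-1-methylcyclohexane-1-carboxylate | COC(=O)[C@@]1(C)CCC/C(=C/CO[Si](C)(C)C(C)(C)C)[C@H]1O[Si](C)(C)C(C)(C)C | intermediate
19 | methyl (1R,2R,3Z)-3-(2-bromoethylidene)-2-[(tert-butyldimethylsilyl)oxy]-1-methylcyclohexane-1-carboxylate | COC(=O)[C@]1(C)CCC/C(=C/CBr)[C@H]1O[Si](C)(C)C(C)(C)C | intermediate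
20 | methyl (1S,2R,3Z)-3-(2-bromoethylidene)-2-[(tert-butyldimethylsilyl)oxy]-1-methylcyclohexane-1-carboxylate | COC(=O)[C@@]1(C)CCC/C(=C/CBr)[C@H]1O[Si](C)(C)C(C)(C)C | intermediate
21 | methyl (1S,2R,3Z)-2-[(tert-butyldimethylsilyl)oxy]-1-methyl-3-[2-(phenylsulfonyl)ethylidene]cyclohexane-1-carboxylate | COC(=O)[C@@]1(C)CCC/C(=C/CS(=O)(=O)c2ccccc2)[C@H]1O[Si](C)(C)C(C)(C)C | intermediate
22 | lithium salt of 21 deprotonated at C8′ | COC(=O)[C@@]1(C)CCC/C(=C/[CH-]S(=O)(=O)c2ccccc2)[C@H]1O[Si](C)(C)C(C)(C)C.[Li+] | intermediate (not isolated)
23 | coupled diester sulfone: ring A (1R,2R,3Z) and ring B (1′S,2′R,3′Z) joined C7–C8–C8′–C7′, CO2CH3 on C1 and C1′, OTBS on C2 and C2′, PhSO2 on C8′ (both epimers) | COC(=O)[C@]1(C)CCC/C(=C/CC(S(=O)(=O)c3ccccc3)/C=C2/CCC[C@](C)(C(=O)OC)[C@@H]2O[Si](C)(C)C(C)(C)C)[C@H]1O[Si](C)(C)C(C)(C)C | intermediate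
24 | bis(hydroxymethyl) diene: CH2OH on C1 and C1′, OTBS on C2 and C2′ (1S,2R,1′R,2′R,3Z,3′Z) | OC[C@]1(C)CCC/C(=C/CC/C=C2/CCC[C@](C)(CO)[C@@H]2O[Si](C)(C)C(C)(C)C)[C@H]1O[Si](C)(C)C(C)(C)C | intermediate
25 | dialdehyde: CHO on C1 and C1′, OTBS on C2 and C2′ (1R,2R,1′S,2′R,3Z,3′Z) | O=C[C@]1(C)CCC/C(=C/CC/C=C2/CCC[C@](C)(C=O)[C@@H]2O[Si](C)(C)C(C)(C)C)[C@H]1O[Si](C)(C)C(C)(C)C | intermediate
26 | 1-chloro-3-methylbut-2-ene | CC(C)=CCCl | starting material
27 | 3-methylbut-2-enylbarium chloride | CC(C)=CC[Ba]Cl | intermediate (not isolated)
28 | bis(homoallylic alcohol): 1-hydroxy-4-methylpent-3-enyl on C1 and C1′, OTBS on C2 and C2′ (1S,2R,1′R,2′R,3Z,3′Z; epimers at both new carbinols) | CC(C)=CCC(O)[C@]1(C)CCC/C(=C/CC/C=C2/CCC[C@](C)(C(O)CC=C(C)C)[C@@H]2O[Si](C)(C)C(C)(C)C)[C@H]1O[Si](C)(C)C(C)(C)C | intermediate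
29 | bis(tert-butyldimethylsilyl) ether of the target (1R,2R,1′S,2′R,3Z,3′Z) | CC(C)=CCC(=O)[C@]1(C)CCC/C(=C/CC/C=C2/CCC[C@](C)(C(=O)CC=C(C)C)[C@@H]2O[Si](C)(C)C(C)(C)C)[C@H]1O[Si](C)(C)C(C)(C)C | intermediate
30 | CNP0297042.3: ring A (1R,2R,3Z)-2-hydroxy-1-methyl-1-(4-methylpent-3-enoyl)cyclohexane, ring B its (1′S,2′R,3′Z) isomer, joined C3=C7–C8–C8′–C7′=C3′ | CC(C)=CCC(=O)[C@]1(C)CCC/C(=C/CC/C=C2/CCC[C@](C)(C(=O)CC=C(C)C)[C@@H]2O)[C@H]1O | target

## Step count and least certain steps

Total step count: 16. Longest linear sequence: 13 (steps 1, 2, 3, 5, 7, 9, 10, 11, 12, 13, 14, 15, 16).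

**Step 2 (key step).** Catalyst control may be incomplete for the antipode of 4 in which the preferred chelate conformation forces hydride to the more hindered face. Chelation by the side-chain ester may compete and deliver hydride to the opposite face. The doubly α-branched ketone may also react slowly. Each would lower the enantiopurity of one series. Fallback: from 4, reduction without a chiral reagent (NaBH4, MeOH, then acid) gives the racemic saturated lactones F1; under the conditions of step 3 these give the racemic butenolide of the 7R*,7aR* series F2 and the racemic butenolide of the 7S*,7aR* series F3. They are separated from each other on silica, and each is resolved on a chiral stationary phase by preparative HPLC; the 7aR enantiomers are 11 and 12, where the route is rejoined. This replaces asymmetric catalysis by a resolution and uses half of the material.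

**Step 8 (and its twin, step 9).** The secondary silyl ether may also be lost, or the allylic bromide may close onto the C2 oxygen with loss of the silyl group to give a dihydrofuran; reversible bromide addition may scramble the alkene geometry. Fallback: from 17, the primary silyl ether is cleaved selectively (HF·pyridine buffered with pyridine, THF, 0 °C) to the primary allylic alcohol F4, which is brominated under Appel conditions (CBr4, PPh3, CH2Cl2, −20 °C) to return at 19. In the same way 18 gives the primary allylic alcohol F5 and returns at 20.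

**Step 12.** Hydride may be delivered to the wrong allyl terminus (the alkene moves to C7′=C8′), the π-allyl may equilibrate (loss of the Z geometry), or ester reduction may be incomplete. Fallback: the sulfone is avoided. From 20, active barium at −78 °C gives the allylbarium chloride F6, which couples at its α-carbon with bromide 19 (α,α′-selective allylbarium–allyl halide cross-coupling, geometry retained) to the sulfone-free diester F7; LiAlH4 in THF at 0 °C reduces both esters and returns at 24. The ester groups limit this to low temperature and short reaction time.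

**Step 14.** A share of attack through the γ-carbon (reverse prenylation) may occur, or addition may stop after one of the two neopentyl aldehydes has reacted. Fallback: from 25, the lithium salt of 3-methylbut-2-enyl phenyl sulfone (n-BuLi, THF, −78 °C; two molecules are taken up), which can only react at its α-carbon, adds to both aldehydes to give the bis(β-hydroxy sulfone) F8. Dess–Martin oxidation gives the bis(β-keto sulfone) F9, and SmI2 in THF/MeOH at −78 °C removes both sulfonyl groups, with α-protonation of the dienolates, to return at 29.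

## Further compounds

F1 | step 2 | methyl 7-methyl-2-oxooctahydro-1-benzofuran-7-carboxylate (racemic, all diastereomers) | COC(=O)C1(C)CCCC2CC(=O)OC12
F2 | step 2 | racemic methyl (7R*,7aR*)-7-methyl-2-oxo-2,4,5,6,7,7a-hexahydro-1-benzofuran-7-carboxylate | COC(=O)[C@]1(C)CCCC2=CC(=O)O[C@@H]12.COC(=O)[C@@]1(C)CCCC2=CC(=O)O[C@H]12
F3 | step 2 | racemic methyl (7S*,7aR*)-7-methyl-2-oxo-2,4,5,6,7,7a-hexahydro-1-benzofuran-7-carboxylate | COC(=O)[C@@]1(C)CCCC2=CC(=O)O[C@@H]12.COC(=O)[C@]1(C)CCCC2=CC(=O)O[C@H]12
F4 | step 8 | methyl (1R,2R,3Z)-2-[(tert-butyldimethylsilyl)oxy]-3-(2-hydroxyethylidene)-1-methylcyclohexane-1-carboxylate | COC(=O)[C@]1(C)CCC/C(=C/CO)[C@H]1O[Si](C)(C)C(C)(C)C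
F5 | step 8 | methyl (1S,2R,3Z)-2-[(tert-butyldimethylsilyl)oxy]-3-(2-hydroxyethylidene)-1-methylcyclohexane-1-carboxylate | COC(=O)[C@@]1(C)CCC/C(=C/CO)[C@H]1O[Si](C)(C)C(C)(C)C
F6 | step 12 | allylbarium chloride derived from 20 (barium on C8′) | COC(=O)[C@@]1(C)CCC/C(=C/C[Ba]Cl)[C@H]1O[Si](C)(C)C(C)(C)C
F7 | step 12 | sulfone-free coupled diester (ring A 1R,2R,3Z; ring B 1′S,2′R,3′Z; OTBS on C2 and C2′) | COC(=O)[C@]1(C)CCC/C(=C/CC/C=C2/CCC[C@](C)(C(=O)OC)[C@@H]2O[Si](C)(C)C(C)(C)C)[C@H]1O[Si](C)(C)C(C)(C)C
F8 | step 14 | bis(β-hydroxy sulfone): 1-hydroxy-4-methyl-2-(phenylsulfonyl)pent-3-enyl on C1 and C1′ (epimer mixture), OTBS on C2 and C2′ | CC(C)=CC(S(=O)(=O)c3ccccc3)C(O)[C@]1(C)CCC/C(=C/CC/C=C2/CCC[C@](C)(C(O)C(C=C(C)C)S(=O)(=O)c4ccccc4)[C@@H]2O[Si](C)(C)C(C)(C)C)[C@H]1O[Si](C)(C)C(C)(C)C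
F9 | step 14 | bis(β-keto sulfone): 4-methyl-2-(phenylsulfonyl)pent-3-enoyl on C1 and C1′ (epimer mixture), OTBS on C2 and C2′ | CC(C)=CC(S(=O)(=O)c3ccccc3)C(=O)[C@]1(C)CCC/C(=C/CC/C=C2/CCC[C@](C)(C(=O)C(C=C(C)C)S(=O)(=O)c4ccccc4)[C@@H]2O[Si](C)(C)C(C)(C)C)[C@H]1O[Si](C)(C)C(C)(C)C
A1 | alternative 1 | 1-[(1R,2R,3Z)-3-(2-bromoethylidene)-2-[(tert-butyldimethylsilyl)oxy]-1-methylcyclohexyl]-4-methylpent-3-en-1-one | CC(C)=CCC(=O)[C@]1(C)CCC/C(=C/CBr)[C@H]1O[Si](C)(C)C(C)(C)C
A2 | alternative 1 | C2-symmetric (1R,2R,1′R,2′R,3Z,3′Z) diastereomer of the target | CC(C)=CCC(=O)[C@]1(C)CCC/C(=C/CC/C=C2/CCC[C@@](C)(C(=O)CC=C(C)C)[C@@H]2O)[C@H]1O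
A3 | alternative 2 | acyclic C30 diketo dialdehyde (both enals Z, CHO cis to the central chain; CH(CH3) centres unassigned) | CC(C)=CCC(=O)C(C)CCC/C(C=O)=C/CC/C=C(C=O)/CCCC(C)C(=O)CC=C(C)C
A4 | alternative 3 | methyl 2-formyl-2-methylhept-6-ynoate | COC(=O)C(C)(C=O)CCCC#C
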